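(The earlier runs and the new flask are calculated with constants of no real substance, and the scatter is random.)

| flask | D | G | remark | time | volume of the second phase over the first |
|---|---|---|---|---|---|
| Friday's | 1 M | 1.4 M | run made earlier |  |  |
| flask | 1.0 M | 0.900 M |  | 30 min | 1.0 |

Friday's run (percent of the D charged)

| time / min | E / % | D / % |
|---|---|---|
| 1.33 | 15.7 | 84.6 |
| 2.50 | 12.8 | 87.8 |
| 4.00 | 7.0 | 92.7 |
| 5.00 | 5.4 | 94.7 |
| 6.00 | 3.8 | 96.3 |

(scatter of a reading: 0.5 percentage points)

- time, not beyond 30 min, at which the flask holds most E
- the amount of E, in percent of the D charged, at that time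

We begin with the slow part of Friday's run, its late fading. In Friday's run E and D sum to 100% at the first reading, so we take E as D lent out and returned, and we freeze D, never read below 84.6% there, at its charge. With D frozen, E forms by a pseudo-first-order step in the reagent. We therefore take E as the difference of two exponentials, its height proportional to the G charged and its shape unchanged by that charge.

The fade rate, the rate at which E decays once its rise is over, comes from the readings at 2.50 min and 6.00 min: 0.347 min⁻¹. Carried back to zero time, that line starts at 30.5%. At 1.33 min the line stands higher than the reading, by 3.5 percentage points, and we read this shortfall as the unfinished rise, which gives a rise rate of 1.63 min⁻¹. The two rates put the peak at ln(rise/fade)/(rise − fade) = 1.21 min. Scaling the line to the flask's G gives 19.6%, and so a height of 10.1%.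

The weak link is the rise rate: its shortfall is taken at the one reading at 1.33 min, which scatters by 0.5 points. Moving that reading by this much each way gives rise rates of 1.52 min⁻¹ and 1.74 min⁻¹. The peak then falls at 1.26 min or 1.16 min, with heights of 9.77% and 10.5%. We commit to 1.21 min and 10.1%.

The forecast gives 1.05 min (from 0.6 min to 1.8 min), earlier than our time, and 10% (from 8% to 12.5%), adding: “the peak is an extrapolation”.

The flask peaks at 1.25 min with 10.1% of E.

    Z ⇌ G, rate k1*([Z] - [G]/K1) per volume of the first phase (partition coefficient = 2.00, kL = 0.0560 s⁻¹)
    D + Z ⇌ E (K = 0.840 L mol⁻¹, k = 0.0250 L mol⁻¹ s⁻¹)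
    Z → Q (k = 0.0270 s⁻¹)

At that peak D stands at 89.9% of its charge. The line starting at 19.6% and decaying at the fade rate gives 0.108% at 15.0 min, and this flask then holds 0.104%. For a neighbouring flask with the same charges, read at 8.0 min, the line gives 1.22%, and that flask holds 1.23%.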